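## Analysis of the target

The target is a bisabolane-type sesquiterpenoid diester built on a cyclohexanone ring. The ring is numbered C1 (ketone), C2 (epoxide carbon bearing the methyl group), C3 (epoxide CH), C4 (CH2), C5 (CH bearing the side chain) and C6 (CH–OAc). The side chain begins with the 1,1-disubstituted alkene carbon C7 (=CH2) and continues with the angeloylated carbinol C8 and a prenyl group. There are five stereocentres, C2, C3, C5, C6 and C8, all S. On the ring the C5 side chain and the C6 acetate are trans, and the cis-fused epoxide oxygen lies on the face of the side chain, trans to the acetate. C8 is separated from C5 by the sp2 carbon C7, so it cannot be relayed from the ring and needs its own control element. The molecule is fragile: an epoxy ketone next to an epimerisable acetoxy centre, an angelate that isomerises to the tiglate, an allylic ester at C8, and three alkenes besides the one that must be epoxidised. The difficulty is therefore the order of events: C6, C1, C2 and C3 must be oxygenated on defined faces, one alkene out of four must be epoxidised, and the methylene must sit exactly between C5 and C8. The plan rests on two features. C1 and C6 are adjacent oxygen-bearing carbons with the threo pattern of tartaric acid. The C4–C5 bond and the C7 methylene are the bond and the cation terminus of the natural bisabolane ring closure, so closing C4–C5 with an allyl cation and ending the charge at C7 with a silyl group gives the ring, the C2=C3 alkene and the methylene in one operation.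

## Retrosynthetic reasoning

**30 back to 27 (C–O bonds only).** The ketone of 30 comes from the C1 carbinol 29, the acetate of 29 from epoxy diol 28, and the epoxide of 28 from cyclohexene diol 27. The allylic C1 hydroxyl is the only handle that can steer an oxidant to C2=C3 in the presence of three other alkenes, and it lies on the face where the epoxide must go. It is therefore kept as an alcohol until the epoxide is in place and oxidised last, because the epoxy ketone next to the acetoxy centre is the least robust array in the route.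

**27 back to 26 (ketal).** The two ring oxygens are carried as a trans-fused acetonide. As ethers they do not ionise in the cation step, and the strained trans ring is released under mild acid.

**26 back to 23 (C4–C5, the key disconnection).** C4–C5 is the only ring bond whose cleavage leaves an allyl cation (C4, C3, C2) on one side and an alkene that can end the charge at C7 on the other, while keeping the C1–C6 diol unit intact. The forward reaction gains the ring, the C5 stereocentre, the C2=C3 alkene and the C7 methylene. It must ionise only the C4 acetate, close the six-membered ring, place the chain trans to the C6 oxygen, and lose silicon so that the alkene appears only at C7=CH2.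

**23 back to 19 and 20 (ester bonds).** The C4 acetate is installed last (22 to 23) so that no later reagent meets the ionisable ester. Before that the C8 hydroxyl of 19 is esterified with angelic acid 20 (giving 21) and the C4 silyl ether is removed (22). Having the angelate in place before the ring closure saves a protecting group at C8.

**19 back to 17 (C8–CH2 bond and the prenyl alkene).** C8 is insulated from the other stereocentres, so it is set by a chiral allylborane adding to enal 17 (giving 18). The vinyl group is then turned into the prenyl group by cross-metathesis (19). A prenyl metal would add through its γ-carbon and give the wrong skeleton, which is why the bond is cut this way.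

**17 back to 11 and 14 (C5=C7).** The trisubstituted allylsilane is cut at its double bond: aldehyde 11 (C5) and phosphonate 14, which already carries the silylmethyl group on C7 and the future C8 as an ester. The forward olefination must place the ester cis to C6, so that in 23 the silyl group points away from the dioxolane. Reduction and re-oxidation (15, 16, 17) adjust C8 to the aldehyde. Phosphonate 14 comes from 12 and 13.

**11 back to 6 (C2–CH3 bond).** The (Z)-trisubstituted alkene of the C4 arm is cut at the methyl group: syn addition of a methylcopper reagent to ynoate 6 gives 7 with the ester cis to C1 by mechanism. Olefination of a methyl ketone at C2=C3 was not chosen, because stabilised phosphorus reagents tend to put the ester trans to the branched C1. Reduction (8), silylation (9), release of the second terminus (10) and oxidation lead to 11.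

**6 back to 1 (C2–C3 and C3–C4, then desymmetrisation).** The alkyne carbons are added to aldehyde 3 through dibromoalkene 4 and alkynyllithium 5. Aldehyde 3 comes from mono-ether 2, and 2 from the commercial C2-symmetric diol 1 of the tartrate chiral pool. The two hydroxyls of 1 are equivalent, so the desymmetrisation raises no stereochemical question.

## Alternatives that were turned down

**Alternative 1:** Two ring bonds, C5–C6 and C3–C4, are cut at once, so that the carbocycle arises from a [4+2] cycloaddition of 3-methylfuran A1 with the acrylimide A2. The furan oxygen bridges C3 and C6 and is meant to end as the C6 oxygen. In the forward direction a chiral copper bis(oxazoline) Lewis acid would give the endo oxabicycle A3, with the C5 acyl group trans to the C6–O bond.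
- For it: one catalytic asymmetric step from two simple achiral compounds sets the ring, the C5/C6 relationship and the absolute configuration. On speed of reaching an enantioenriched ring it is clearly stronger than the chosen route, which needs eighteen steps before its ring closure.
- Against it for this target: A3 has oxygen on C3 and C6 but none on C1 and C2, and its alkene is at C1=C2. The bridge must be opened at C3 without losing C6–O, C1 must be oxygenated and an alkene re-made at C2=C3 before the epoxide can be placed. These are several redox steps on a bicycle prone to cycloreversion. The regiochemistry of a 3-substituted furan with an acrylate-type dienophile is only moderately biased. The whole side chain (C7 methylene from the imide carbonyl, C8 with its own stereocentre, prenyl, angelate) must still be grown from the imide.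
- Comparison: the chosen route has every ring oxygen at its final carbon from the start, closes the ring with the side chain complete and forms C7=CH2 regiospecifically.

**Alternative 2:** The C2=C3 double bond of an enone is cut. The acyclic dienone A4 carries a methacryloyl unit (C1, C2) and an allyl group (C4, C3), and ring-closing metathesis with a ruthenium alkylidene catalyst would give cyclohexenone A5.
- For it: metathesis is the most dependable six-ring closure and tolerates ketone and acetate. C1 and C6 are already at their final oxidation level in A5. On reliability of the ring-forming step it is stronger than a cation cyclisation.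
- Against it for this target: A4 must already hold the anti C5/C6 pair and C8, all made by acyclic stereocontrol, and its acetoxy ketone is epimerisable at C6 throughout. The prenyl alkene has to stay masked (an acetal in A5) and C8 silylated, so acetal hydrolysis, olefination, desilylation and angeloylation follow on a sensitive ring. The decisive point is the epoxide: alkaline peroxide adds to 5-substituted 2-methylcyclohexenones trans to the 5-substituent, the wrong face here, and A5 has no hydroxyl to direct an oxidant. A reduction, directed epoxidation and re-oxidation would be needed.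
- Comparison: the chosen route keeps C1 as an alcohol exactly for that direction and closes the ring with the full side chain in place.

**Alternative 3:** The C1–C2 bond is cut. Aldehyde A6 carries a (Z)-iodoalkene (C2, C3), and a coupling mediated by divalent chromium with nickel catalysis (Nozaki–Hiyama–Kishi) would close the ring to cyclohexenol A7, with a free C1 hydroxyl and a 4-methoxybenzyl ether on C6.
- For it: the conditions are mild and spare esters, the angelate and the prenyl group. The product has the allylic hydroxyl needed to direct the epoxide. The C1 and C6 oxygens emerge differentiated, so the regioselective acetylation of the chosen route (step 22) is unnecessary. On that point it is stronger.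
- Against it for this target: the C1 carbinol is a new stereocentre formed next to the C6 ether. Only its trans isomer directs the epoxide correctly, and the balance of Felkin and chelation control in a ring-forming addition is hard to predict. A6 needs C5 and C6 set by an acyclic method, a configurationally labile alkoxy aldehyde and a (Z)-iodoalkene. The chromium salt is used in excess, and the benzylic ether must later be cleaved oxidatively beside electron-rich alkenes.
- Comparison: the chosen route takes C1 and C6 from the chiral pool, so its ring closure creates only C5, under conformational control. The price is the selective acetylation at the end.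

Key step: step 19

Remark: atoms are numbered C1–C8 as in the analysis; the C5=C7 geometry of 23 is not transferred to 26 and is made with C8 cis to C6 so that the silyl group lies away from the dioxolane.
Remark: commercial 2,3-O-isopropylidene-L-threitol 1, the reduced acetonide of L-tartrate, is taken as the chiral starting material.

## Route

Step 1
Reactants: 1 (4S,5S)-2,2-dimethyl-1,3-dioxolane-4,5-dimethanol (2,3-O-isopropylidene-L-threitol)
Product: 2 [(4S,5S)-5-{[(4-methoxybenzyl)oxy]methyl}-2,2-dimethyl-1,3-dioxolan-4-yl]methanol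
Conditions: NaH (1.0 equiv), THF/DMF, 0 °C; 4-methoxybenzyl chloride (1.0 equiv), Bu4NI (cat.), 0 °C to rt
Reagents that add atoms: 4-methoxybenzyl chloride, COc1ccc(CCl)cc1
Why: Williamson etherification; the two hydroxyls of the C2-symmetric diol are homotopic, so one equivalent of base and halide should give a single mono-ether without touching a stereocentre, and a little bis-ether and recovered 1 are separated.

Step 2
Reactants: 2 [(4S,5S)-5-{[(4-methoxybenzyl)oxy]methyl}-2,2-dimethyl-1,3-dioxolan-4-yl]methanol
Product: 3 (4R,5S)-5-{[(4-methoxybenzyl)oxy]methyl}-2,2-dimethyl-1,3-dioxolane-4-carbaldehyde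
Conditions: (COCl)2, DMSO, CH2Cl2, −78 °C; Et3N, −78 to 0 °C
Reagents that add atoms: none
Why: Swern oxidation stops at the aldehyde; the trans-dioxolane is the thermodynamically favoured arrangement, so the α-centre is not at risk, and 3 is used directly.

Step 3
Reactants: 3 (4R,5S)-5-{[(4-methoxybenzyl)oxy]methyl}-2,2-dimethyl-1,3-dioxolane-4-carbaldehyde
Product: 4 (4S,5S)-4-(2,2-dibromoethenyl)-5-{[(4-methoxybenzyl)oxy]methyl}-2,2-dimethyl-1,3-dioxolane
Conditions: CBr4, PPh3, Et3N, CH2Cl2, 0 °C
Reagents that add atoms: carbon tetrabromide, BrC(Br)(Br)Br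
Why: Ramirez–Corey–Fuchs dibromo-olefination, a Wittig-type reaction of Ph3P=CBr2; Et3N buffers the medium so that the acetonide and the benzylic ether survive.

Step 4
Reactants: 4 (4S,5S)-4-(2,2-dibromoethenyl)-5-{[(4-methoxybenzyl)oxy]methyl}-2,2-dimethyl-1,3-dioxolane
Product: 6 methyl 3-[(4S,5S)-5-{[(4-methoxybenzyl)oxy]methyl}-2,2-dimethyl-1,3-dioxolan-4-yl]prop-2-ynoate, via alkynyllithium 5 (not isolated)
Conditions: n-BuLi (2.1 equiv), THF, −78 °C; ClCO2Me, −78 to 0 °C
Reagents that add atoms: methyl chloroformate, COC(=O)Cl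
Why: Second stage of the Corey–Fuchs sequence: Br/Li exchange, rearrangement to the alkyne and deprotonation give 5, which is C-acylated by the chloroformate; the alkyne carbons are C2 and C3 and the ester carbon is C4.

Step 5
Reactants: 6 methyl 3-[(4S,5S)-5-{[(4-methoxybenzyl)oxy]methyl}-2,2-dimethyl-1,3-dioxolan-4-yl]prop-2-ynoate
Product: 7 methyl (2Z)-3-[(4S,5S)-5-{[(4-methoxybenzyl)oxy]methyl}-2,2-dimethyl-1,3-dioxolan-4-yl]but-2-enoate
Conditions: Me2CuLi (from CuI and MeLi), THF, −78 °C; MeOH then aq. NH4Cl at −78 °C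
Reagents that add atoms: lithium dimethylcuprate, [Li+].C[Cu-]C
Why: Conjugate carbocupration of a 2-ynoate is a syn addition, so protonation at −78 °C with retention should put H on C3 cis to the new methyl group and the ester cis to C1, the (Z) geometry that later lets C4 reach C5. Quenching cold avoids equilibration through the allenoate.

Step 6
Reactants: 7 methyl (2Z)-3-[(4S,5S)-5-{[(4-methoxybenzyl)oxy]methyl}-2,2-dimethyl-1,3-dioxolan-4-yl]but-2-enoate
Product: 8 (2Z)-3-[(4S,5S)-5-{[(4-methoxybenzyl)oxy]methyl}-2,2-dimethyl-1,3-dioxolan-4-yl]but-2-en-1-ol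
Conditions: i-Bu2AlH (2.5 equiv), CH2Cl2, −78 °C; aq. potassium sodium tartrate
Reagents that add atoms: none
Why: 1,2-Reduction of the enoate by i-Bu2AlH at low temperature should give the allylic alcohol without touching the alkene geometry.

Step 7
Reactants: 8 (2Z)-3-[(4S,5S)-5-{[(4-methoxybenzyl)oxy]methyl}-2,2-dimethyl-1,3-dioxolan-4-yl]but-2-en-1-ol
Product: 9 tert-butyl{[(2Z)-3-[(4S,5S)-5-{[(4-methoxybenzyl)oxy]methyl}-2,2-dimethyl-1,3-dioxolan-4-yl]but-2-en-1-yl]oxy}dimethylsilane
Conditions: t-BuMe2SiCl, imidazole, CH2Cl2, rt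
Reagents that add atoms: tert-butyldimethylsilyl chloride, CC(C)(C)[Si](C)(C)Cl
Why: Standard silylation; the C4 oxygen must be an ether while the other arm is built, because the hydride reduction and basic steps that follow would not spare an acetate.

Step 8
Reactants: 9 tert-butyl{[(2Z)-3-[(4S,5S)-5-{[(4-methoxybenzyl)oxy]methyl}-2,2-dimethyl-1,3-dioxolan-4-yl]but-2-en-1-yl]oxy}dimethylsilane
Product: 10 [(4S,5S)-5-[(2Z)-4-{[tert-butyl(dimethyl)silyl]oxy}but-2-en-2-yl]-2,2-dimethyl-1,3-dioxolan-4-yl]methanol
Conditions: DDQ (1.2 equiv), CH2Cl2/pH 7 buffer, 0 °C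
Reagents that add atoms: none
Why: Oxidative cleavage of the 4-methoxybenzyl ether by DDQ (hydride abstraction, then hydrolysis of the oxocarbenium ion) is orthogonal to the silyl ether and the acetonide; it is placed before the allylsilane exists.

Step 9
Reactants: 10 [(4S,5S)-5-[(2Z)-4-{[tert-butyl(dimethyl)silyl]oxy}but-2-en-2-yl]-2,2-dimethyl-1,3-dioxolan-4-yl]methanol
Product: 11 (4R,5S)-5-[(2Z)-4-{[tert-butyl(dimethyl)silyl]oxy}but-2-en-2-yl]-2,2-dimethyl-1,3-dioxolane-4-carbaldehyde
Conditions: Dess–Martin periodinane, NaHCO3, CH2Cl2, 0 °C to rt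
Reagents that add atoms: none
Why: Buffered Dess–Martin oxidation should give the alkoxy aldehyde (C5) without epimerisation at C6 or loss of the silyl ether; 11 is used at once.

Step 10
Reactants: 12 methyl [bis(2,2,2-trifluoroethoxy)phosphoryl]acetate; 13 (iodomethyl)trimethylsilane
Product: 14 methyl 2-[bis(2,2,2-trifluoroethoxy)phosphoryl]-3-(trimethylsilyl)propanoate (racemic)
Conditions: NaH, DMF, 0 °C; then 13, 50 °C
Reagents that add atoms: none
Why: C-Alkylation of the stabilised phosphonoacetate anion by the primary iodide, an SN2 reaction made easy by the α-silyl group; the new stereocentre is lost in the next step, so the racemate is used.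

Step 11
Reactants: 11 (4R,5S)-5-[(2Z)-4-{[tert-butyl(dimethyl)silyl]oxy}but-2-en-2-yl]-2,2-dimethyl-1,3-dioxolane-4-carbaldehyde; 14 methyl 2-[bis(2,2,2-trifluoroethoxy)phosphoryl]-3-(trimethylsilyl)propanoate
Product: 15 methyl (2E)-3-[(4S,5S)-5-[(2Z)-4-{[tert-butyl(dimethyl)silyl]oxy}but-2-en-2-yl]-2,2-dimethyl-1,3-dioxolan-4-yl]-2-[(trimethylsilyl)methyl]prop-2-enoate (ester cis to C6)
Conditions: 14, KN(SiMe3)2, 18-crown-6, THF, −78 °C; then 11, −78 °C
Reagents that add atoms: none
Why: Still–Gennari variant of the Horner–Wadsworth–Emmons reaction: with the electron-poor bis(trifluoroethyl) phosphonate and a dissociated potassium counter-ion the first adduct eliminates faster than it equilibrates, which should place the ester (future C8) cis to C6 and the silylmethyl group trans to it. The descriptor is E only because CH2SiMe3 outranks the ester; the allylsilane arrives complete in this step.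

Step 12
Reactants: 15 methyl (2E)-3-[(4S,5S)-5-[(2Z)-4-{[tert-butyl(dimethyl)silyl]oxy}but-2-en-2-yl]-2,2-dimethyl-1,3-dioxolan-4-yl]-2-[(trimethylsilyl)methyl]prop-2-enoate
Product: 16 (2E)-3-[(4S,5S)-5-[(2Z)-4-{[tert-butyl(dimethyl)silyl]oxy}but-2-en-2-yl]-2,2-dimethyl-1,3-dioxolan-4-yl]-2-[(trimethylsilyl)methyl]prop-2-en-1-ol
Conditions: i-Bu2AlH (2.5 equiv), CH2Cl2, −78 °C; aq. potassium sodium tartrate
Reagents that add atoms: none
Why: 1,2-Reduction of the enoate; silyl ether, acetonide and allylsilane are inert to the hydride at −78 °C.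

Step 13
Reactants: 16 (2E)-3-[(4S,5S)-5-[(2Z)-4-{[tert-butyl(dimethyl)silyl]oxy}but-2-en-2-yl]-2,2-dimethyl-1,3-dioxolan-4-yl]-2-[(trimethylsilyl)methyl]prop-2-en-1-ol
Product: 17 (2E)-3-[(4S,5S)-5-[(2Z)-4-{[tert-butyl(dimethyl)silyl]oxy}but-2-en-2-yl]-2,2-dimethyl-1,3-dioxolan-4-yl]-2-[(trimethylsilyl)methyl]prop-2-enal
Conditions: Dess–Martin periodinane, NaHCO3, CH2Cl2, 0 °C
Reagents that add atoms: none
Why: Neutral Dess–Martin oxidation of the allylic alcohol should give the α-substituted enal without acid or base that could isomerise the double bond or protodesilylate the allylsilane; 17 is used directly.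

Step 14
Reactants: 17 (2E)-3-[(4S,5S)-5-[(2Z)-4-{[tert-butyl(dimethyl)silyl]oxy}but-2-en-2-yl]-2,2-dimethyl-1,3-dioxolan-4-yl]-2-[(trimethylsilyl)methyl]prop-2-enal
Product: 18 (1E,3S)-1-[(4S,5S)-5-[(2Z)-4-{[tert-butyl(dimethyl)silyl]oxy}but-2-en-2-yl]-2,2-dimethyl-1,3-dioxolan-4-yl]-2-[(trimethylsilyl)methyl]hexa-1,5-dien-3-ol
Conditions: (−)-Ipc2B(allyl) (from (+)-α-pinene), Et2O, −78 °C; then NaOH, H2O2, 0 °C to rt
Reagents that add atoms: (−)-B-allyldiisopinocampheylborane, C=CCB([C@@H]1C[C@@H]2C[C@H]([C@H]1C)C2(C)C)[C@@H]1C[C@@H]2C[C@H]([C@H]1C)C2(C)C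
Why: Brown allylboration through a closed chair transition state; the (+)-α-pinene-derived reagent adds allyl to the Si face of the aldehyde, which corresponds to (S) at C8 because C7 outranks the allyl CH2. The remote dioxolane centres are not expected to interfere, so control is by the reagent.

Step 15
Reactants: 18 (1E,3S)-1-[(4S,5S)-5-[(2Z)-4-{[tert-butyl(dimethyl)silyl]oxy}but-2-en-2-yl]-2,2-dimethyl-1,3-dioxolan-4-yl]-2-[(trimethylsilyl)methyl]hexa-1,5-dien-3-ol
Product: 19 (1E,3S)-1-[(4S,5S)-5-[(2Z)-4-{[tert-butyl(dimethyl)silyl]oxy}but-2-en-2-yl]-2,2-dimethyl-1,3-dioxolan-4-yl]-6-methyl-2-[(trimethylsilyl)methyl]hepta-1,5-dien-3-ol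
Conditions: 2-methylbut-2-ene (excess), second-generation Grubbs catalyst RuCl2(=CHPh)(PCy3)(H2IMes) (5 mol %), CH2Cl2, 40 °C
Reagents that add atoms: 2-methylbut-2-ene, CC=C(C)C
Why: Olefin cross-metathesis: only the monosubstituted alkene of 18 should enter the catalytic cycle, the trisubstituted alkenes being spectators, and exchange with the excess trisubstituted partner turns the vinyl group into the prenyl group with loss of propene.

Step 16
Reactants: 19 (1E,3S)-1-[(4S,5S)-5-[(2Z)-4-{[tert-butyl(dimethyl)silyl]oxy}but-2-en-2-yl]-2,2-dimethyl-1,3-dioxolan-4-yl]-6-methyl-2-[(trimethylsilyl)methyl]hepta-1,5-dien-3-ol; 20 angelic acid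
Product: 21 (1E,3S)-1-[(4S,5S)-5-[(2Z)-4-{[tert-butyl(dimethyl)silyl]oxy}but-2-en-2-yl]-2,2-dimethyl-1,3-dioxolan-4-yl]-6-methyl-2-[(trimethylsilyl)methyl]hepta-1,5-dien-3-yl (2Z)-2-methylbut-2-enoate
Conditions: 20, 2,4,6-trichlorobenzoyl chloride, Et3N, toluene, rt; then 19, 80 °C
Reagents that add atoms: none
Why: Yamaguchi-type esterification through the mixed anhydride, run without a nucleophilic catalyst because such catalysts add reversibly to the activated angeloyl unit and isomerise it to the tiglate; C8 is not touched.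

Step 17
Reactants: 21 (1E,3S)-1-[(4S,5S)-5-[(2Z)-4-{[tert-butyl(dimethyl)silyl]oxy}but-2-en-2-yl]-2,2-dimethyl-1,3-dioxolan-4-yl]-6-methyl-2-[(trimethylsilyl)methyl]hepta-1,5-dien-3-yl (2Z)-2-methylbut-2-enoate
Product: 22 (1E,3S)-1-[(4S,5S)-5-[(2Z)-4-hydroxybut-2-en-2-yl]-2,2-dimethyl-1,3-dioxolan-4-yl]-6-methyl-2-[(trimethylsilyl)methyl]hepta-1,5-dien-3-yl (2Z)-2-methylbut-2-enoate
Conditions: Bu4NF, AcOH (1:1), THF, 0 °C to rt
Reagents that add atoms: none
Why: Fluoride cleaves the primary allylic Si–O bond; buffering with AcOH keeps the medium near neutral so that the angelate and the C–SiMe3 bond of the allylsilane should persist.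

Step 18
Reactants: 22 (1E,3S)-1-[(4S,5S)-5-[(2Z)-4-hydroxybut-2-en-2-yl]-2,2-dimethyl-1,3-dioxolan-4-yl]-6-methyl-2-[(trimethylsilyl)methyl]hepta-1,5-dien-3-yl (2Z)-2-methylbut-2-enoate
Product: 23 (1E,3S)-1-[(4S,5S)-5-[(2Z)-4-acetoxybut-2-en-2-yl]-2,2-dimethyl-1,3-dioxolan-4-yl]-6-methyl-2-[(trimethylsilyl)methyl]hepta-1,5-dien-3-yl (2Z)-2-methylbut-2-enoate
Conditions: Ac2O, pyridine, DMAP (cat.), CH2Cl2, 0 °C
Reagents that add atoms: acetic anhydride, CC(=O)OC(C)=O
Why: Acylation of the only free hydroxyl installs the ionisable group last, so that nothing after it can attack the allylic acetate.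

Step 19
Reactants: 23 (1E,3S)-1-[(4S,5S)-5-[(2Z)-4-acetoxybut-2-en-2-yl]-2,2-dimethyl-1,3-dioxolan-4-yl]-6-methyl-2-[(trimethylsilyl)methyl]hepta-1,5-dien-3-yl (2Z)-2-methylbut-2-enoate
Product: 26 (3S)-6-methyl-2-[(3aS,4S,7aS)-2,2,7-trimethyl-3a,4,5,7a-tetrahydro-1,3-benzodioxol-4-yl]hepta-1,5-dien-3-yl (2Z)-2-methylbut-2-enoate, via allyl cation 24 (not isolated), via β-silyl cation 25 (not isolated)
Conditions: SnCl4 (1.2 equiv), 2,6-di-tert-butylpyridine (0.3 equiv), CH2Cl2 (0.005 M), −78 to −40 °C; aq. NaHCO3
Reagents that add atoms: none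
Why: SnCl4 binds the acetate carbonyl and ionises the primary allylic C4–O bond to the (Z)-configured allyl cation 24, delocalised over C4, C3 and C2; the γ-carbon C5 of the allylsilane attacks C4, and the resulting cation 25 at C7, stabilised by the β-silicon, collapses by loss of the silyl group to chloride, which places the new double bond at C7=CH2 and nowhere else. The closest known reactions are the Lewis acid promoted cyclisation of neryl esters to the terpinyl skeleton and the intramolecular Hosomi–Sakurai-type capture of allyl cations by allylsilanes. The six-membered ring closes with the allyl cation double bond C2=C3 inside the ring and the allylsilane double bond outside it (6-exo with respect to C5=C7); attack at C2 would need a four-membered ring and is not expected. The only new stereocentre is C5: because C7 is fully substituted, allylic 1,3-strain holds the C6–H bond in the plane of C5=C7, the tether through C1 then delivers C4 to one face only, and in the chair-like transition state the two acetonide oxygens and the C7 arm are all equatorial, so the side chain should come out trans to the C6 oxygen. The (Z) geometry at C2=C3 fixed in step 5 is what lets C4 reach C5, and the trans-dioxolane holds the two arms gauche, the only conformer that can close. Chemoselectivity rests on the primary acetate giving an allyl cation with a tertiary terminus, which ionises more easily at −78 °C than the secondary C8 angelate or the ether-type C1–O and C6–O bonds; the hindered pyridine removes adventitious HCl that would protodesilylate the allylsilane. The silyl group sits trans to C6 on C5=C7, so it can stay anti to the incoming C4 without meeting the dioxolane.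

Step 20
Reactants: 26 (3S)-6-methyl-2-[(3aS,4S,7aS)-2,2,7-trimethyl-3a,4,5,7a-tetrahydro-1,3-benzodioxol-4-yl]hepta-1,5-dien-3-yl (2Z)-2-methylbut-2-enoate
Product: 27 (3S)-2-[(1S,5S,6S)-5,6-dihydroxy-4-methylcyclohex-3-en-1-yl]-6-methylhepta-1,5-dien-3-yl (2Z)-2-methylbut-2-enoate
Conditions: AcOH/H2O/THF (3:1:1), 45 °C
Reagents that add atoms: none
Why: Acid hydrolysis of the ketal; the trans-fused dioxolane on a six-membered ring is strained and should open under acid mild enough to leave the allylic C1–O bond, the angelate and the prenyl group alone.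

Step 21
Reactants: 27 (3S)-2-[(1S,5S,6S)-5,6-dihydroxy-4-methylcyclohex-3-en-1-yl]-6-methylhepta-1,5-dien-3-yl (2Z)-2-methylbut-2-enoate
Product: 28 (3S)-2-[(1S,3S,4S,5R,6R)-4,5-dihydroxy-6-methyl-7-oxabicyclo[4.1.0]heptan-3-yl]-6-methylhepta-1,5-dien-3-yl (2Z)-2-methylbut-2-enoate
Conditions: VO(acac)2 (5 mol %), t-BuOOH (1.5 equiv, in decane), CH2Cl2, 0 °C to rt
Reagents that add atoms: tert-butyl hydroperoxide, CC(C)(C)OO
Why: Vanadium-catalysed hydroxyl-directed epoxidation: the vanadate ester of the allylic C1 hydroxyl delivers the peroxide oxygen to C2=C3 on its own face, which is cis to the C5 side chain and trans to the C6 oxygen, and so sets C2 and C3. The prenyl, exocyclic and angelate double bonds have no allylic hydroxyl and should react far more slowly.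

Step 22
Reactants: 28 (3S)-2-[(1S,3S,4S,5R,6R)-4,5-dihydroxy-6-methyl-7-oxabicyclo[4.1.0]heptan-3-yl]-6-methylhepta-1,5-dien-3-yl (2Z)-2-methylbut-2-enoate
Product: 29 (3S)-2-[(1S,3S,4S,5R,6R)-4-acetoxy-5-hydroxy-6-methyl-7-oxabicyclo[4.1.0]heptan-3-yl]-6-methylhepta-1,5-dien-3-yl (2Z)-2-methylbut-2-enoate
Conditions: Ac2O (1.05 equiv), 2,4,6-collidine, CH2Cl2, −40 to 0 °C
Reagents that add atoms: acetic anhydride, CC(=O)OC(C)=O
Why: Kinetic acylation of the more accessible hydroxyl: the C6 hydroxyl is an ordinary equatorial secondary alcohol, whereas the C1 hydroxyl lies next to the fully substituted epoxide carbon C2, is inductively deactivated by the epoxide oxygen and hydrogen-bonded to it, so a slight excess of anhydride with a hindered base at low temperature should acetylate O6 first.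

Step 23
Reactants: 29 (3S)-2-[(1S,3S,4S,5R,6R)-4-acetoxy-5-hydroxy-6-methyl-7-oxabicyclo[4.1.0]heptan-3-yl]-6-methylhepta-1,5-dien-3-yl (2Z)-2-methylbut-2-enoate
Product: 30 (3S)-2-[(1S,3S,4S,6S)-4-acetoxy-6-methyl-5-oxo-7-oxabicyclo[4.1.0]heptan-3-yl]-6-methylhepta-1,5-dien-3-yl (2Z)-2-methylbut-2-enoate
Conditions: Dess–Martin periodinane, NaHCO3, CH2Cl2, 0 °C to rt
Reagents that add atoms: none
Why: Buffered Dess–Martin oxidation of the remaining secondary alcohol should give the epoxy ketone without base that could epimerise C6, open the epoxide or isomerise the angelate.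

## Compound list

1 | (4S,5S)-2,2-dimethyl-1,3-dioxolane-4,5-dimethanol (2,3-O-isopropylidene-L-threitol) | OC[C@@H]1OC(C)(C)O[C@H]1CO | starting material
2 | [(4S,5S)-5-{[(4-methoxybenzyl)oxy]methyl}-2,2-dimethyl-1,3-dioxolan-4-yl]methanol | OC[C@@H]1OC(C)(C)O[C@H]1COCc1ccc(OC)cc1 | intermediate
3 | (4R,5S)-5-{[(4-methoxybenzyl)oxy]methyl}-2,2-dimethyl-1,3-dioxolane-4-carbaldehyde | O=C[C@@H]1OC(C)(C)O[C@H]1COCc1ccc(OC)cc1 | intermediate
4 | (4S,5S)-4-(2,2-dibromoethenyl)-5-{[(4-methoxybenzyl)oxy]methyl}-2,2-dimethyl-1,3-dioxolane | BrC(Br)=C[C@@H]1OC(C)(C)O[C@H]1COCc1ccc(OC)cc1 | intermediate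
5 | {[(4S,5S)-5-{[(4-methoxybenzyl)oxy]methyl}-2,2-dimethyl-1,3-dioxolan-4-yl]ethynyl}lithium | [Li]C#C[C@@H]1OC(C)(C)O[C@H]1COCc1ccc(OC)cc1 | intermediate (not isolated)
6 | methyl 3-[(4S,5S)-5-{[(4-methoxybenzyl)oxy]methyl}-2,2-dimethyl-1,3-dioxolan-4-yl]prop-2-ynoate | COC(=O)C#C[C@@H]1OC(C)(C)O[C@H]1COCc1ccc(OC)cc1 | intermediate
7 | methyl (2Z)-3-[(4S,5S)-5-{[(4-methoxybenzyl)oxy]methyl}-2,2-dimethyl-1,3-dioxolan-4-yl]but-2-enoate | COC(=O)/C=C(C)\[C@@H]1OC(C)(C)O[C@H]1COCc1ccc(OC)cc1 | intermediate
8 | (2Z)-3-[(4S,5S)-5-{[(4-methoxybenzyl)oxy]methyl}-2,2-dimethyl-1,3-dioxolan-4-yl]but-2-en-1-ol | OC/C=C(C)\[C@@H]1OC(C)(C)O[C@H]1COCc1ccc(OC)cc1 | intermediate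
9 | tert-butyl{[(2Z)-3-[(4S,5S)-5-{[(4-methoxybenzyl)oxy]methyl}-2,2-dimethyl-1,3-dioxolan-4-yl]but-2-en-1-yl]oxy}dimethylsilane | CC(C)(C)[Si](C)(C)OC/C=C(C)\[C@@H]1OC(C)(C)O[C@H]1COCc1ccc(OC)cc1 | intermediate
10 | [(4S,5S)-5-[(2Z)-4-{[tert-butyl(dimethyl)silyl]oxy}but-2-en-2-yl]-2,2-dimethyl-1,3-dioxolan-4-yl]methanol | CC(C)(C)[Si](C)(C)OC/C=C(C)\[C@@H]1OC(C)(C)O[C@H]1CO | intermediate
11 | (4R,5S)-5-[(2Z)-4-{[tert-butyl(dimethyl)silyl]oxy}but-2-en-2-yl]-2,2-dimethyl-1,3-dioxolane-4-carbaldehyde | CC(C)(C)[Si](C)(C)OC/C=C(C)\[C@@H]1OC(C)(C)O[C@H]1C=O | intermediate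
12 | methyl [bis(2,2,2-trifluoroethoxy)phosphoryl]acetate | COC(=O)CP(=O)(OCC(F)(F)F)OCC(F)(F)F | starting material
13 | (iodomethyl)trimethylsilane | C[Si](C)(C)CI | starting material
14 | methyl 2-[bis(2,2,2-trifluoroethoxy)phosphoryl]-3-(trimethylsilyl)propanoate (racemic) | COC(=O)C(C[Si](C)(C)C)P(=O)(OCC(F)(F)F)OCC(F)(F)F | intermediate
15 | methyl (2E)-3-[(4S,5S)-5-[(2Z)-4-{[tert-butyl(dimethyl)silyl]oxy}but-2-en-2-yl]-2,2-dimethyl-1,3-dioxolan-4-yl]-2-[(trimethylsilyl)methyl]prop-2-enoate (ester cis to C6) | CC(C)(C)[Si](C)(C)OC/C=C(C)\[C@@H]1OC(C)(C)O[C@H]1/C=C(/C[Si](C)(C)C)C(=O)OC | intermediate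
16 | (2E)-3-[(4S,5S)-5-[(2Z)-4-{[tert-butyl(dimethyl)silyl]oxy}but-2-en-2-yl]-2,2-dimethyl-1,3-dioxolan-4-yl]-2-[(trimethylsilyl)methyl]prop-2-en-1-ol | CC(C)(C)[Si](C)(C)OC/C=C(C)\[C@@H]1OC(C)(C)O[C@H]1/C=C(/C[Si](C)(C)C)CO | intermediate
17 | (2E)-3-[(4S,5S)-5-[(2Z)-4-{[tert-butyl(dimethyl)silyl]oxy}but-2-en-2-yl]-2,2-dimethyl-1,3-dioxolan-4-yl]-2-[(trimethylsilyl)methyl]prop-2-enal | CC(C)(C)[Si](C)(C)OC/C=C(C)\[C@@H]1OC(C)(C)O[C@H]1/C=C(/C[Si](C)(C)C)C=O | intermediate
18 | (1E,3S)-1-[(4S,5S)-5-[(2Z)-4-{[tert-butyl(dimethyl)silyl]oxy}but-2-en-2-yl]-2,2-dimethyl-1,3-dioxolan-4-yl]-2-[(trimethylsilyl)methyl]hexa-1,5-dien-3-ol | CC(C)(C)[Si](C)(C)OC/C=C(C)\[C@@H]1OC(C)(C)O[C@H]1/C=C(/C[Si](C)(C)C)[C@H](CC=C)O | intermediate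
19 | (1E,3S)-1-[(4S,5S)-5-[(2Z)-4-{[tert-butyl(dimethyl)silyl]oxy}but-2-en-2-yl]-2,2-dimethyl-1,3-dioxolan-4-yl]-6-methyl-2-[(trimethylsilyl)methyl]hepta-1,5-dien-3-ol | CC(C)(C)[Si](C)(C)OC/C=C(C)\[C@@H]1OC(C)(C)O[C@H]1/C=C(/C[Si](C)(C)C)[C@H](CC=C(C)C)O | intermediate
20 | angelic acid, (2Z)-2-methylbut-2-enoic acid | C/C=C(/C)C(=O)O | starting material
21 | (1E,3S)-1-[(4S,5S)-5-[(2Z)-4-{[tert-butyl(dimethyl)silyl]oxy}but-2-en-2-yl]-2,2-dimethyl-1,3-dioxolan-4-yl]-6-methyl-2-[(trimethylsilyl)methyl]hepta-1,5-dien-3-yl (2Z)-2-methylbut-2-enoate | CC(C)(C)[Si](C)(C)OC/C=C(C)\[C@@H]1OC(C)(C)O[C@H]1/C=C(/C[Si](C)(C)C)[C@H](CC=C(C)C)OC(=O)/C(C)=C\C | intermediate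
22 | (1E,3S)-1-[(4S,5S)-5-[(2Z)-4-hydroxybut-2-en-2-yl]-2,2-dimethyl-1,3-dioxolan-4-yl]-6-methyl-2-[(trimethylsilyl)methyl]hepta-1,5-dien-3-yl (2Z)-2-methylbut-2-enoate | OC/C=C(C)\[C@@H]1OC(C)(C)O[C@H]1/C=C(/C[Si](C)(C)C)[C@H](CC=C(C)C)OC(=O)/C(C)=C\C | intermediate
23 | (1E,3S)-1-[(4S,5S)-5-[(2Z)-4-acetoxybut-2-en-2-yl]-2,2-dimethyl-1,3-dioxolan-4-yl]-6-methyl-2-[(trimethylsilyl)methyl]hepta-1,5-dien-3-yl (2Z)-2-methylbut-2-enoate (key-step precursor; C8 cis to C6 on C5=C7) | CC(=O)OC/C=C(C)\[C@@H]1OC(C)(C)O[C@H]1/C=C(/C[Si](C)(C)C)[C@H](CC=C(C)C)OC(=O)/C(C)=C\C | intermediate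
24 | allyl cation from 23 by loss of acetate (charge over C4, C3 and C2) | [CH2+]/C=C(C)\[C@@H]1OC(C)(C)O[C@H]1/C=C(/C[Si](C)(C)C)[C@H](CC=C(C)C)OC(=O)/C(C)=C\C | intermediate (not isolated)
25 | cyclised β-silyl cation (C4–C5 formed, charge at C7) | C[Si](C)(C)C[C+]([C@H](CC=C(C)C)OC(=O)/C(C)=C\C)[C@@H]1CC=C(C)[C@@H]2OC(C)(C)O[C@@H]12 | intermediate (not isolated)
26 | (3S)-6-methyl-2-[(3aS,4S,7aS)-2,2,7-trimethyl-3a,4,5,7a-tetrahydro-1,3-benzodioxol-4-yl]hepta-1,5-dien-3-yl (2Z)-2-methylbut-2-enoate (key-step product) | C=C([C@H](CC=C(C)C)OC(=O)/C(C)=C\C)[C@@H]1CC=C(C)[C@@H]2OC(C)(C)O[C@@H]12 | intermediate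
27 | (3S)-2-[(1S,5S,6S)-5,6-dihydroxy-4-methylcyclohex-3-en-1-yl]-6-methylhepta-1,5-dien-3-yl (2Z)-2-methylbut-2-enoate | C=C([C@H](CC=C(C)C)OC(=O)/C(C)=C\C)[C@@H]1CC=C(C)[C@H](O)[C@H]1O | intermediate
28 | (3S)-2-[(1S,3S,4S,5R,6R)-4,5-dihydroxy-6-methyl-7-oxabicyclo[4.1.0]heptan-3-yl]-6-methylhepta-1,5-dien-3-yl (2Z)-2-methylbut-2-enoate | C=C([C@H](CC=C(C)C)OC(=O)/C(C)=C\C)[C@@H]1C[C@@H]2O[C@]2(C)[C@H](O)[C@H]1O | intermediate
29 | (3S)-2-[(1S,3S,4S,5R,6R)-4-acetoxy-5-hydroxy-6-methyl-7-oxabicyclo[4.1.0]heptan-3-yl]-6-methylhepta-1,5-dien-3-yl (2Z)-2-methylbut-2-enoate | C=C([C@H](CC=C(C)C)OC(=O)/C(C)=C\C)[C@@H]1C[C@@H]2O[C@]2(C)[C@H](O)[C@H]1OC(C)=O | intermediate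
30 | (3S)-2-[(1S,3S,4S,6S)-4-acetoxy-6-methyl-5-oxo-7-oxabicyclo[4.1.0]heptan-3-yl]-6-methylhepta-1,5-dien-3-yl (2Z)-2-methylbut-2-enoate (CNP0150645.2) | C=C([C@H](CC=C(C)C)OC(=O)/C(C)=C\C)[C@@H]1C[C@@H]2O[C@]2(C)C(=O)[C@H]1OC(C)=O | target

## Step count and least certain steps

Total: 23 steps. Longest linear sequence: 22 steps (1 to 30); step 10 prepares phosphonate 14 separately.

**Step 19 (key step).** The cation may not be captured productively. The allylsilane is flanked by the oxygen-bearing carbons C6 and C8 and is a weak nucleophile, so proton loss from the allyl cation or return of chloride can outrun ring closure. The tin halide can also complex the dioxolane oxygens and bring about opening of the acetonide or 1,4-elimination of the C6 oxygen with loss of the silyl group, and ionisation of the secondary allylic angelate would scramble C8. Fallback: set out from alcohol 22 and convert it into the (Z)-allylic bromide F1 (CBr4, PPh3, 2,6-lutidine, CH2Cl2, −20 °C). Ionise F1 with a halophile in place of an oxophilic Lewis acid (AgOCOCF3, 2,6-di-tert-butylpyridine, CH2Cl2, −78 °C). Silver bromide precipitates, no Lewis acid is left to bind the acetonide or the esters, and the silyl group leaves as its trifluoroacetate. The same ring closure then rejoins the route at 26.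

**Step 22 (selective acetylation).** Discrimination between two hindered secondary hydroxyls may be poor, giving the regioisomeric acetate and the diacetate; the steric and electronic bias toward O6 is real but modest. Fallback: set out from diol 27 and use the allylic nature of the C1 hydroxyl instead of a rate difference.
- MnO2 (CH2Cl2, rt) oxidises only the allylic alcohol to the hydroxy enone F2.
- Ac2O/pyridine acetylates the single remaining hydroxyl to the acetoxy enone F3.
- NaBH4 with CeCl3·7H2O (MeOH, −78 °C) should return the C1 carbinol by axial hydride delivery as the allylic alcohol F4, with the hydroxyl trans to the acetate as in 27.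
- VO(acac)2/t-BuOOH then epoxidises F4 under direction of its only hydroxyl and rejoins the route at 29.

This costs two more steps and makes the hydride addition the uncertain point.

**Step 11 (olefination with 14).** The α-branched, silicon-bearing phosphonate anion may add sluggishly to the hindered aldehyde, or the ester-cis selectivity may erode; the alkylation in step 10 may also over-alkylate. Fallback: set out from aldehyde 11.
- CBr4/PPh3/Et3N gives the dibromoalkene F5.
- Palladium-catalysed coupling with Me3SiCH2ZnCl (from Me3SiCH2MgCl and ZnCl2; PdCl2(DPEphos), THF) replaces selectively the bromine trans to C6 and gives the (Z)-bromoalkene F6.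
- Br/Li exchange (t-BuLi, Et2O, −78 °C) and formylation with DMF rejoin the route at enal 17 and make steps 12 and 13 unnecessary.

**Step 16 (angeloylation).** Isomerisation of the activated angeloyl unit to the tigloyl unit, or slow acylation of the hindered allylic alcohol at the temperature needed, are the likely problems. Fallback: set out from alcohol 19 and esterify it with 2-[bis(2,2,2-trifluoroethoxy)phosphoryl]propanoic acid (DCC, DMAP, CH2Cl2) to the phosphonopropionate F7. A Still–Gennari olefination of F7 with acetaldehyde (KN(SiMe3)2, 18-crown-6, THF, −78 °C) builds the (Z)-2-methylbut-2-enoate on the molecule and rejoins the route at 21.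

## Further compounds

F1 | step 19 | (1E,3S)-1-[(4S,5S)-5-[(2Z)-4-bromobut-2-en-2-yl]-2,2-dimethyl-1,3-dioxolan-4-yl]-6-methyl-2-[(trimethylsilyl)methyl]hepta-1,5-dien-3-yl (2Z)-2-methylbut-2-enoate | BrC/C=C(C)\[C@@H]1OC(C)(C)O[C@H]1/C=C(/C[Si](C)(C)C)[C@H](CC=C(C)C)OC(=O)/C(C)=C\C
F2 | step 22 | (3S)-2-[(1S,6S)-6-hydroxy-4-methyl-5-oxocyclohex-3-en-1-yl]-6-methylhepta-1,5-dien-3-yl (2Z)-2-methylbut-2-enoate | C=C([C@H](CC=C(C)C)OC(=O)/C(C)=C\C)[C@@H]1CC=C(C)C(=O)[C@H]1O
F3 | step 22 | (3S)-2-[(1S,6S)-6-acetoxy-4-methyl-5-oxocyclohex-3-en-1-yl]-6-methylhepta-1,5-dien-3-yl (2Z)-2-methylbut-2-enoate | C=C([C@H](CC=C(C)C)OC(=O)/C(C)=C\C)[C@@H]1CC=C(C)C(=O)[C@H]1OC(C)=O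
F4 | step 22 | (3S)-2-[(1S,5S,6S)-6-acetoxy-5-hydroxy-4-methylcyclohex-3-en-1-yl]-6-methylhepta-1,5-dien-3-yl (2Z)-2-methylbut-2-enoate | C=C([C@H](CC=C(C)C)OC(=O)/C(C)=C\C)[C@@H]1CC=C(C)[C@H](O)[C@H]1OC(C)=O
F5 | step 11 | tert-butyl{[(2Z)-3-[(4S,5S)-5-(2,2-dibromoethenyl)-2,2-dimethyl-1,3-dioxolan-4-yl]but-2-en-1-yl]oxy}dimethylsilane | CC(C)(C)[Si](C)(C)OC/C=C(C)\[C@@H]1OC(C)(C)O[C@H]1C=C(Br)Br
F6 | step 11 | {[(2Z)-3-[(4S,5S)-5-[(1Z)-2-bromo-3-(trimethylsilyl)prop-1-en-1-yl]-2,2-dimethyl-1,3-dioxolan-4-yl]but-2-en-1-yl]oxy}(tert-butyl)dimethylsilane | CC(C)(C)[Si](C)(C)OC/C=C(C)\[C@@H]1OC(C)(C)O[C@H]1/C=C(/C[Si](C)(C)C)Br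
F7 | step 16 | (1E,3S)-1-[(4S,5S)-5-[(2Z)-4-{[tert-butyl(dimethyl)silyl]oxy}but-2-en-2-yl]-2,2-dimethyl-1,3-dioxolan-4-yl]-6-methyl-2-[(trimethylsilyl)methyl]hepta-1,5-dien-3-yl 2-[bis(2,2,2-trifluoroethoxy)phosphoryl]propanoate | CC(C)(C)[Si](C)(C)OC/C=C(C)\[C@@H]1OC(C)(C)O[C@H]1/C=C(/C[Si](C)(C)C)[C@H](CC=C(C)C)OC(=O)C(C)P(=O)(OCC(F)(F)F)OCC(F)(F)F
A1 | alternative 1 | 3-methylfuran | Cc1ccoc1
A2 | alternative 1 | 3-acryloyl-1,3-oxazolidin-2-one | C=CC(=O)N1CCOC1=O
A3 | alternative 1 | endo 7-oxabicyclo[2.2.1]hept-2-ene imide (C5 acyl trans to the C6–O bridge) | O=C(N1CCOC1=O)[C@@H]2C[C@@H]3C(C)=C[C@H]2O3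
A4 | alternative 2 | acyclic dienone with methacryloyl and allyl units | C=C([C@H](CC(OC)OC)O[Si](C)(C)C(C)(C)C)[C@H](CC=C)[C@H](OC(C)=O)C(=O)C(C)=C
A5 | alternative 2 | trans-6-acetoxy-5-alkenyl-2-methylcyclohex-2-enone | C=C([C@H](CC(OC)OC)O[Si](C)(C)C(C)(C)C)[C@@H]1CC=C(C)C(=O)[C@H]1OC(C)=O
A6 | alternative 3 | acyclic aldehyde with (Z)-iodoalkene | C=C([C@H](CC=C(C)C)OC(=O)/C(C)=C\C)[C@H](C/C=C(C)\I)[C@H](OCc1ccc(OC)cc1)C=O
A7 | alternative 3 | 2-methylcyclohex-2-enol with C6 4-methoxybenzyl ether | C=C([C@H](CC=C(C)C)OC(=O)/C(C)=C\C)[C@@H]1CC=C(C)[C@H](O)[C@H]1OCc2ccc(OC)cc2
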